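**Retrosynthetic overview**

- Endgame: the two primary TBS ethers are removed last, the C15 ester comes from Steglich acylation with the TBS-protected (S)-Roche acid, and the α-methylene lactone is the oxidised form of a 2-methoxy-3-methylenetetrahydrofuran.
- Key disconnection C7–C11: the five-membered O-heterocycle (C11–C12–O–C8–C7) is closed on a preformed ten-membered ring by 5-exo cyclization of a C11 vinyl radical, carried on O8 as a 2-bromoallyl mixed acetal, onto C7 of a ring diene C4=C5–C6=C7.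
- Enabling feature: in the ten-membered carbocycle C7 is vicinal to the oxygen-bearing C8 and homoallylic to the C4=C5 alkene, so C4=C5–C6H2 is what an allyl radical leaves after C11 adds to a diene terminus and hydrogen is captured at C6; both C6=C7 geometries and both acetal epimers converge on one C7 configuration.
- The ten-membered ring is formed first, by diene–ene ring-closing metathesis at C6=C7 of an acyclic tetraenol; its C8 centre and C1=C10 geometry come from (R)-2-vinyloxirane and triethyl phosphonoacetate through a temporary C14–O8 butyrolactone (one-pot epoxide opening, lactonization, HWE), which is then reduced.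
- The C4=C5 geometry comes from copper-catalysed anti-carbomagnesiation/iodination of propargyl alcohol and Stille vinylation. Ring order: ten-membered carbocycle, then the lactone ring.

Key step: step 10

Remark on numbering: germacranolide positions are used. C1–C10 are the ring carbons (C8 carries the lactone oxygen, C7 the lactone carbon C11), C12 is the lactone carbonyl, C13 the exocyclic methylene, C14 the CH2O on C10 and C15 the CH2O on C4.

Assumption: (R)-2-vinyloxirane, the Grignard reagent 2 (THF solution), methoxyallene and methyl (S)-3-hydroxy-2-methylpropanoate are taken as purchasable.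

Remark on the C6=C7 geometry: 15 and 17 are drawn as the ring-cis C6=C7 isomers expected from the ring closure; any ring-trans isomer would be carried along, because this geometry disappears in step 10.

**Route**

Step 1
Reactants: 1 prop-2-yn-1-ol; 2 [2-(1,3-dioxolan-2-yl)ethyl]magnesium bromide
Product: 4 (2Z)-2-[2-(1,3-dioxolan-2-yl)ethyl]-3-iodoprop-2-en-1-ol, via alkenylmagnesium alkoxide 3 (not isolated)
Conditions: 2 (3 equiv), CuI (10 mol%), THF, −10 °C → rt; then I2, −78 → 0 °C; aq. work-up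
Reagents that add atoms: iodine, [I][I]
Why: Copper-catalysed anti-carbomagnesiation of the propargylic alkoxide should place the alkyl group on the internal carbon and magnesium on the terminal carbon cis to the CH2O group (five-membered chelate), so that iodinolysis with retention gives the (Z)-iodide that fixes the later C4=C5 geometry; no stereocentre is formed.

Step 2
Reactants: 4 (2Z)-2-[2-(1,3-dioxolan-2-yl)ethyl]-3-iodoprop-2-en-1-ol; 5 tributyl(vinyl)stannane
Product: 6 (2Z)-2-[2-(1,3-dioxolan-2-yl)ethyl]penta-2,4-dien-1-ol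
Conditions: Pd(PPh3)4 (5 mol%), CuI (10 mol%), DMF, rt → 40 °C
Reagents that add atoms: none
Why: Stille coupling of an alkenyl iodide with a vinylstannane proceeds with retention of the alkene geometry and tolerates the free allylic alcohol.

Step 3
Reactants: 6 (2Z)-2-[2-(1,3-dioxolan-2-yl)ethyl]penta-2,4-dien-1-ol
Product: 7 2-[(3Z)-3-{[(4-methoxybenzyl)oxy]methyl}hexa-3,5-dien-1-yl]-1,3-dioxolane
Conditions: NaH, 4-methoxybenzyl chloride, Bu4NI (cat.), THF/DMF, 0 °C → rt
Reagents that add atoms: 4-methoxybenzyl chloride, COc1ccc(CCl)cc1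
Why: Williamson etherification of the primary alkoxide gives the PMB ether that keeps C15 distinct from C14 through the later reduction.

Step 4
Reactants: 7 2-[(3Z)-3-{[(4-methoxybenzyl)oxy]methyl}hexa-3,5-dien-1-yl]-1,3-dioxolane
Product: 8 (4Z)-4-{[(4-methoxybenzyl)oxy]methyl}hepta-4,6-dienal
Conditions: PPTS (0.2 equiv), acetone/H2O (4:1), 50 °C
Reagents that add atoms: water, O
Why: Acid-catalysed acetal hydrolysis with a weak acid should free the aldehyde without ionizing the dienylic PMB ether.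

Step 5
Reactants: 8 (4Z)-4-{[(4-methoxybenzyl)oxy]methyl}hepta-4,6-dienal; 9 triethyl phosphonoacetate; 10 (R)-2-vinyloxirane
Product: 12 (3E,5S)-3-[(4Z)-4-{[(4-methoxybenzyl)oxy]methyl}hepta-4,6-dien-1-ylidene]-5-vinyloxolan-2-one, via sodium phosphonolactone enolate 11 (not isolated)
Conditions: 9, NaH, toluene/THF, 0 °C; 10, 70 °C; then 8, 0 °C → rt
Reagents that add atoms: none
Why: The sodium phosphonoacetate should open the epoxide at its unsubstituted carbon (SN2, the C8 centre is untouched), the alkoxide lactonizes and the released ethoxide generates the α-phosphono lactone anion, whose Horner–Wadsworth–Emmons olefination with 8 should give mainly the (E)-alkylidene lactone (C2 cis to C9), the geometry needed for C1=C10.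

Step 6
Reactants: 12 (3E,5S)-3-[(4Z)-4-{[(4-methoxybenzyl)oxy]methyl}hepta-4,6-dien-1-ylidene]-5-vinyloxolan-2-one
Product: 13 (3S,5E,9Z)-5-(hydroxymethyl)-9-{[(4-methoxybenzyl)oxy]methyl}dodeca-1,5,9,11-tetraen-3-ol
Conditions: i-Bu2AlH (4 equiv), CH2Cl2, −78 → 0 °C; aq. work-up
Reagents that add atoms: none
Why: i-Bu2AlH reduces the conjugated lactone in the 1,2 sense through the lactol to the allylic diol and leaves the diene and the PMB ether alone.

Step 7
Reactants: 13 (3S,5E,9Z)-5-(hydroxymethyl)-9-{[(4-methoxybenzyl)oxy]methyl}dodeca-1,5,9,11-tetraen-3-ol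
Product: 14 (3S,5E,9Z)-5-{[(tert-butyldimethylsilyl)oxy]methyl}-9-{[(4-methoxybenzyl)oxy]methyl}dodeca-1,5,9,11-tetraen-3-ol
Conditions: TBSCl (1.05 equiv), imidazole, CH2Cl2, −20 °C
Reagents that add atoms: tert-butyldimethylsilyl chloride, CC(C)(C)[Si](C)(C)Cl
Why: Silylation of the primary allylic alcohol is much faster than that of the secondary one at low temperature, which leaves the C8 hydroxyl free for the tether.

Step 8
Reactants: 14 (3S,5E,9Z)-5-{[(tert-butyldimethylsilyl)oxy]methyl}-9-{[(4-methoxybenzyl)oxy]methyl}dodeca-1,5,9,11-tetraen-3-ol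
Product: 15 (1S,2Z,4Z,8E)-9-{[(tert-butyldimethylsilyl)oxy]methyl}-5-{[(4-methoxybenzyl)oxy]methyl}cyclodeca-2,4,8-trien-1-ol
Conditions: RuCl2(H2IMes)(=CH-2-(i-PrO)C6H4) (second-generation Hoveyda–Grubbs catalyst, 10 mol%), 1,4-benzoquinone (20 mol%), CH2Cl2 (0.5 mM), 40 °C
Reagents that add atoms: none
Why: Diene–ene ring-closing metathesis between the two monosubstituted termini should form the C6=C7 bond with loss of ethene, the trisubstituted internal alkenes being unreactive and the cis C1=C10 bond lowering transannular strain; no stereocentre is formed.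

Step 9
Reactants: 15 (1S,2Z,4Z,8E)-9-{[(tert-butyldimethylsilyl)oxy]methyl}-5-{[(4-methoxybenzyl)oxy]methyl}cyclodeca-2,4,8-trien-1-ol; 16 methoxyallene
Product: 17 (1S,2Z,4Z,8E)-1-[(2-bromo-1-methoxyprop-2-en-1-yl)oxy]-9-{[(tert-butyldimethylsilyl)oxy]methyl}-5-{[(4-methoxybenzyl)oxy]methyl}cyclodeca-2,4,8-triene (both acetal epimers)
Conditions: 16 (3 equiv), NBS (1.5 equiv), CH2Cl2, −78 → −30 °C
Reagents that add atoms: N-bromosuccinimide, O=C1CCC(=O)N1Br
Why: Bromonium transfer to the central carbon of the electron-rich alkoxyallene gives an oxocarbenium ion that the C8 alcohol traps (haloacetalization, the first half of the Ueno–Stork sequence); the acetal carbon forms as a mixture that is of no consequence.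

Step 10
Reactants: 17 (1S,2Z,4Z,8E)-1-[(2-bromo-1-methoxyprop-2-en-1-yl)oxy]-9-{[(tert-butyldimethylsilyl)oxy]methyl}-5-{[(4-methoxybenzyl)oxy]methyl}cyclodeca-2,4,8-triene
Product: 18 (3aR,5Z,9E,11aS)-10-{[(tert-butyldimethylsilyl)oxy]methyl}-2-methoxy-6-{[(4-methoxybenzyl)oxy]methyl}-3-methylidene-2,3,3a,4,7,8,11,11a-octahydrocyclodeca[b]furan (both C2 epimers)
Conditions: Bu3SnH (1.5 equiv, syringe pump), Et3B (0.3 equiv), air, toluene (5 mM), 0 °C → rt
Reagents that add atoms: none
Why: Bu3Sn• abstracts bromine from the 2-bromoallyl acetal and the σ-vinyl radical at C11 adds to C7, the terminus of the ring diene that the C8 acetal oxygen holds within reach; the C4–C5–C6 allyl radical so formed takes hydrogen from Bu3SnH at its less substituted end C6, which leaves the trisubstituted C4=C5 bond in its ring-trans geometry and the exocyclic methylene already in place. The closest known reaction type is the Ueno–Stork haloacetal radical cyclization in its vinyl-radical form (2-bromoallyl mixed acetals), including closures onto 1,3-dienes that end by reduction of the allyl radical. One ring is closed, the tetrahydrofuran C11–C12–O–C8–C7, in the 5-exo-trig mode. The new stereocentre C7 is controlled by C8: in a ten-membered ring the C8–C9 bond cannot eclipse C6=C7 and stands roughly perpendicular to the diene plane, so the acetal oxygen sits on the opposite face and delivers C11 anti to C9, which puts H7 and H8 trans (7R from 8S) for either geometry of C6=C7; the acetal carbon forms as a mixture that step 12 erases. The step needs 5-exo closure to outrun direct reduction of the vinyl radical, 1,5-hydrogen transfer from C9 and 6-exo attack on C10, which addition to a diene terminus (allyl radical formed) and slow addition of Bu3SnH at high dilution should secure. It also needs hydrogen delivery to C6 and not to C4, which the fully substituted C4 terminus and the greater stability of the trisubstituted alkene should secure.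

Step 11
Reactants: 18 (3aR,5Z,9E,11aS)-10-{[(tert-butyldimethylsilyl)oxy]methyl}-2-methoxy-6-{[(4-methoxybenzyl)oxy]methyl}-3-methylidene-2,3,3a,4,7,8,11,11a-octahydrocyclodeca[b]furan
Product: 19 (3aR,5Z,9E,11aS)-10-{[(tert-butyldimethylsilyl)oxy]methyl}-6-{[(4-methoxybenzyl)oxy]methyl}-3-methylidene-2,3,3a,4,7,8,11,11a-octahydrocyclodeca[b]furan-2-ol (both C2 epimers)
Conditions: PPTS (0.2 equiv), acetone/H2O (5:1), rt
Reagents that add atoms: water, O
Why: Mild acid hydrolysis of the allylic mixed acetal through its oxocarbenium ion should give the lactol without loss of the silyl or PMB ether.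

Step 12
Reactants: 19 (3aR,5Z,9E,11aS)-10-{[(tert-butyldimethylsilyl)oxy]methyl}-6-{[(4-methoxybenzyl)oxy]methyl}-3-methylidene-2,3,3a,4,7,8,11,11a-octahydrocyclodeca[b]furan-2-ol
Product: 20 (3aR,5Z,9E,11aS)-10-{[(tert-butyldimethylsilyl)oxy]methyl}-6-{[(4-methoxybenzyl)oxy]methyl}-3-methylidene-3a,4,7,8,11,11a-hexahydrocyclodeca[b]furan-2(3H)-one
Conditions: TEMPO (0.2 equiv), PhI(OAc)2 (1.5 equiv), CH2Cl2, rt
Reagents that add atoms: none
Why: Oxoammonium (TEMPO) oxidation with PhI(OAc)2 as terminal oxidant converts the lactol into the lactone under nearly neutral conditions, the lactol being the only free hydroxyl.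

Step 13
Reactants: 20 (3aR,5Z,9E,11aS)-10-{[(tert-butyldimethylsilyl)oxy]methyl}-6-{[(4-methoxybenzyl)oxy]methyl}-3-methylidene-3a,4,7,8,11,11a-hexahydrocyclodeca[b]furan-2(3H)-one
Product: 21 (3aR,5Z,9E,11aS)-10-{[(tert-butyldimethylsilyl)oxy]methyl}-6-(hydroxymethyl)-3-methylidene-3a,4,7,8,11,11a-hexahydrocyclodeca[b]furan-2(3H)-one
Conditions: DDQ (1.3 equiv), CH2Cl2/H2O (18:1), 0 °C
Reagents that add atoms: none
Why: Oxidative cleavage of the PMB ether by DDQ through the benzylic oxocarbenium ion leaves the TBS ether, the lactone and the isolated alkenes intact.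

Step 14
Reactants: 22 methyl (2S)-3-hydroxy-2-methylpropanoate
Product: 23 methyl (2S)-3-[(tert-butyldimethylsilyl)oxy]-2-methylpropanoate
Conditions: TBSCl, imidazole, DMF, 0 °C → rt
Reagents that add atoms: tert-butyldimethylsilyl chloride, CC(C)(C)[Si](C)(C)Cl
Why: Standard silylation of the primary alcohol; the stereocentre comes from the Roche ester and is not touched.

Step 15
Reactants: 23 methyl (2S)-3-[(tert-butyldimethylsilyl)oxy]-2-methylpropanoate
Product: 24 (2S)-3-[(tert-butyldimethylsilyl)oxy]-2-methylpropanoic acid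
Conditions: LiOH·H2O, THF/MeOH/H2O, 0 °C → rt; then 1 M HCl to pH 3, 0 °C
Reagents that add atoms: lithium hydroxide, [Li+].[OH-]
Why: Saponification at low temperature should spare the silyl ether and not epimerize the α-centre to a significant extent.

Step 16
Reactants: 21 (3aR,5Z,9E,11aS)-10-{[(tert-butyldimethylsilyl)oxy]methyl}-6-(hydroxymethyl)-3-methylidene-3a,4,7,8,11,11a-hexahydrocyclodeca[b]furan-2(3H)-one; 24 (2S)-3-[(tert-butyldimethylsilyl)oxy]-2-methylpropanoic acid
Product: 25 [(3aR,5Z,9E,11aS)-10-{[(tert-butyldimethylsilyl)oxy]methyl}-3-methylidene-2-oxo-2,3,3a,4,7,8,11,11a-octahydrocyclodeca[b]furan-6-yl]methyl (2S)-3-[(tert-butyldimethylsilyl)oxy]-2-methylpropanoate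
Conditions: DCC, DMAP (0.2 equiv), CH2Cl2, 0 °C → rt
Reagents that add atoms: none
Why: Steglich esterification of the primary allylic alcohol; the side-chain stereocentre is carried in from 24.

Step 17
Reactants: 25 [(3aR,5Z,9E,11aS)-10-{[(tert-butyldimethylsilyl)oxy]methyl}-3-methylidene-2-oxo-2,3,3a,4,7,8,11,11a-octahydrocyclodeca[b]furan-6-yl]methyl (2S)-3-[(tert-butyldimethylsilyl)oxy]-2-methylpropanoate
Product: 26 [(3aR,5Z,9E,11aS)-10-(hydroxymethyl)-3-methylidene-2-oxo-2,3,3a,4,7,8,11,11a-octahydrocyclodeca[b]furan-6-yl]methyl (2S)-3-hydroxy-2-methylpropanoate (CNP0241696.1)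
Conditions: HF·pyridine, pyridine, THF, 0 °C → rt
Reagents that add atoms: none
Why: Buffered fluoride cleavage of both primary TBS ethers should spare the α-methylene lactone and the allylic ester.

**Compound list**

1 | prop-2-yn-1-ol | C#CCO | starting material
2 | [2-(1,3-dioxolan-2-yl)ethyl]magnesium bromide | Br[Mg]CCC1OCCO1 | starting material
3 | bromomagnesium (2Z)-3-(bromomagnesio)-2-[2-(1,3-dioxolan-2-yl)ethyl]prop-2-en-1-olate | Br[Mg]OC/C(CCC1OCCO1)=C\[Mg]Br | intermediate (not isolated)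
4 | (2Z)-2-[2-(1,3-dioxolan-2-yl)ethyl]-3-iodoprop-2-en-1-ol | OC/C(CCC1OCCO1)=C\I | intermediate
5 | tributyl(vinyl)stannane | C=C[Sn](CCCC)(CCCC)CCCC | starting material
6 | (2Z)-2-[2-(1,3-dioxolan-2-yl)ethyl]penta-2,4-dien-1-ol | OC/C(CCC1OCCO1)=C\C=C | intermediate
7 | 2-[(3Z)-3-{[(4-methoxybenzyl)oxy]methyl}hexa-3,5-dien-1-yl]-1,3-dioxolane | COc1ccc(COC/C(CCC2OCCO2)=C\C=C)cc1 | intermediate
8 | (4Z)-4-{[(4-methoxybenzyl)oxy]methyl}hepta-4,6-dienal | COc1ccc(COC/C(CCC=O)=C\C=C)cc1 | intermediate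
9 | triethyl phosphonoacetate | CCOC(=O)CP(=O)(OCC)OCC | starting material
10 | (R)-2-vinyloxirane | C=C[C@@H]1CO1 | starting material
11 | sodium salt (C3 carbanion) of diethyl [(5S)-2-oxo-5-vinyloxolan-3-yl]phosphonate | [Na+].CCOP(=O)(OCC)[C-]1C[C@@H](C=C)OC1=O | intermediate (not isolated)
12 | (3E,5S)-3-[(4Z)-4-{[(4-methoxybenzyl)oxy]methyl}hepta-4,6-dien-1-ylidene]-5-vinyloxolan-2-one | C=C[C@@H]1C/C(=C\CC/C(COCc2ccc(OC)cc2)=C/C=C)C(=O)O1 | intermediate
13 | (3S,5E,9Z)-5-(hydroxymethyl)-9-{[(4-methoxybenzyl)oxy]methyl}dodeca-1,5,9,11-tetraen-3-ol | C=C[C@@H](O)C/C(CO)=C\CC/C(COCc1ccc(OC)cc1)=C/C=C | intermediate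
14 | (3S,5E,9Z)-5-{[(tert-butyldimethylsilyl)oxy]methyl}-9-{[(4-methoxybenzyl)oxy]methyl}dodeca-1,5,9,11-tetraen-3-ol | C=C[C@@H](O)C/C(CO[Si](C)(C)C(C)(C)C)=C\CC/C(COCc1ccc(OC)cc1)=C/C=C | intermediate
15 | (1S,2Z,4Z,8E)-9-{[(tert-butyldimethylsilyl)oxy]methyl}-5-{[(4-methoxybenzyl)oxy]methyl}cyclodeca-2,4,8-trien-1-ol (2Z drawn) | O[C@@H]1/C=C\C=C(/COCc2ccc(OC)cc2)CC/C=C(/CO[Si](C)(C)C(C)(C)C)C1 | intermediate
16 | methoxyallene (1-methoxypropa-1,2-diene) | COC=C=C | starting material
17 | (1S,2Z,4Z,8E)-1-[(2-bromo-1-methoxyprop-2-en-1-yl)oxy]-9-{[(tert-butyldimethylsilyl)oxy]methyl}-5-{[(4-methoxybenzyl)oxy]methyl}cyclodeca-2,4,8-triene (acetal epimers) | C=C(Br)C(OC)O[C@@H]1/C=C\C=C(/COCc2ccc(OC)cc2)CC/C=C(/CO[Si](C)(C)C(C)(C)C)C1 | intermediate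
18 | (3aR,5Z,9E,11aS)-10-{[(tert-butyldimethylsilyl)oxy]methyl}-2-methoxy-6-{[(4-methoxybenzyl)oxy]methyl}-3-methylidene-2,3,3a,4,7,8,11,11a-octahydrocyclodeca[b]furan (C2 epimers) | C=C1C(OC)O[C@H]2C/C(CO[Si](C)(C)C(C)(C)C)=C\CC/C(COCc3ccc(OC)cc3)=C/C[C@H]12 | intermediate
19 | (3aR,5Z,9E,11aS)-10-{[(tert-butyldimethylsilyl)oxy]methyl}-6-{[(4-methoxybenzyl)oxy]methyl}-3-methylidene-2,3,3a,4,7,8,11,11a-octahydrocyclodeca[b]furan-2-ol (C2 epimers) | C=C1C(O)O[C@H]2C/C(CO[Si](C)(C)C(C)(C)C)=C\CC/C(COCc3ccc(OC)cc3)=C/C[C@H]12 | intermediate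
20 | (3aR,5Z,9E,11aS)-10-{[(tert-butyldimethylsilyl)oxy]methyl}-6-{[(4-methoxybenzyl)oxy]methyl}-3-methylidene-3a,4,7,8,11,11a-hexahydrocyclodeca[b]furan-2(3H)-one | C=C1C(=O)O[C@H]2C/C(CO[Si](C)(C)C(C)(C)C)=C\CC/C(COCc3ccc(OC)cc3)=C/C[C@H]12 | intermediate
21 | (3aR,5Z,9E,11aS)-10-{[(tert-butyldimethylsilyl)oxy]methyl}-6-(hydroxymethyl)-3-methylidene-3a,4,7,8,11,11a-hexahydrocyclodeca[b]furan-2(3H)-one | C=C1C(=O)O[C@H]2C/C(CO[Si](C)(C)C(C)(C)C)=C\CC/C(CO)=C/C[C@H]12 | intermediate
22 | methyl (2S)-3-hydroxy-2-methylpropanoate | COC(=O)[C@@H](C)CO | starting material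
23 | methyl (2S)-3-[(tert-butyldimethylsilyl)oxy]-2-methylpropanoate | COC(=O)[C@@H](C)CO[Si](C)(C)C(C)(C)C | intermediate
24 | (2S)-3-[(tert-butyldimethylsilyl)oxy]-2-methylpropanoic acid | OC(=O)[C@@H](C)CO[Si](C)(C)C(C)(C)C | intermediate
25 | [(3aR,5Z,9E,11aS)-10-{[(tert-butyldimethylsilyl)oxy]methyl}-3-methylidene-2-oxo-2,3,3a,4,7,8,11,11a-octahydrocyclodeca[b]furan-6-yl]methyl (2S)-3-[(tert-butyldimethylsilyl)oxy]-2-methylpropanoate | C=C1C(=O)O[C@H]2C/C(CO[Si](C)(C)C(C)(C)C)=C\CC/C(COC(=O)[C@@H](C)CO[Si](C)(C)C(C)(C)C)=C/C[C@H]12 | intermediate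
26 | [(3aR,5Z,9E,11aS)-10-(hydroxymethyl)-3-methylidene-2-oxo-2,3,3a,4,7,8,11,11a-octahydrocyclodeca[b]furan-6-yl]methyl (2S)-3-hydroxy-2-methylpropanoate | C=C1C(=O)O[C@H]2C/C(CO)=C\CC/C(COC(=O)[C@@H](C)CO)=C/C[C@H]12 | target

**Step count and risks**

Total step count: 17. Longest linear sequence: 15 steps (steps 1–13, 16 and 17, from prop-2-yn-1-ol).

Steps most likely to fail:

1. Step 8 (ring-closing metathesis). Intermolecular metathesis (dimers, oligomers) and olefin migration by ruthenium hydrides may outrun closure of the strained ten-membered triene. Fallback: close the ring one stage earlier, on lactone 12, where the butyrolactone locks C8, C9, C10 and the (E)-alkylidene bond into a turn that brings the vinyl group and the diene terminus together. Ring-closing metathesis of 12 under the same high-dilution regime would give the bridged lactone (1E,5Z,7Z,9S)-5-{[(4-methoxybenzyl)oxy]methyl}-10-oxabicyclo[7.2.1]dodeca-1,5,7-trien-11-one F1. Reduction with i-Bu2AlH would open it to the ring diol (1S,2Z,4Z,8E)-9-(hydroxymethyl)-5-{[(4-methoxybenzyl)oxy]methyl}cyclodeca-2,4,8-trien-1-ol F2, and selective silylation of its primary alcohol (TBSCl, imidazole, −20 °C) comes back to the route at 15.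

2. Step 10 (radical cyclization). Hydrogen transfer to the vinyl radical (from Bu3SnH, or from the allylic C9–H by a 1,5-shift) may precede ring closure, or C11 may be delivered to the wrong face of C7. Fallback: use an alkyl radical, which is reduced and translocated far more slowly, and introduce C13 afterwards. From 15, ethyl vinyl ether and NBS would give the bromoacetal (1S,2Z,4Z,8E)-1-(2-bromo-1-ethoxyethoxy)-9-{[(tert-butyldimethylsilyl)oxy]methyl}-5-{[(4-methoxybenzyl)oxy]methyl}cyclodeca-2,4,8-triene F3. Bu3SnH/Et3B would close it 5-exo onto C7 to the ethyl acetal (3aR,5Z,9E,11aS)-10-{[(tert-butyldimethylsilyl)oxy]methyl}-2-ethoxy-6-{[(4-methoxybenzyl)oxy]methyl}-2,3,3a,4,7,8,11,11a-octahydrocyclodeca[b]furan F4. PPTS in wet acetone would give the corresponding lactol, the 2-ol F5, and TEMPO/PhI(OAc)2 the saturated lactone (3aR,5Z,9E,11aS)-10-{[(tert-butyldimethylsilyl)oxy]methyl}-6-{[(4-methoxybenzyl)oxy]methyl}-3a,4,7,8,11,11a-hexahydrocyclodeca[b]furan-2(3H)-one F6. Formylation (NaH, ethyl formate) would give the sodium enolate of the 3-(hydroxymethylidene) lactone F7, and aqueous formaldehyde would convert it by deformylative methylenation into 20, where the route is rejoined.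

3. Step 9 (haloacetalization). NBS may attack the ring diene or the trisubstituted alkenes (bromo-etherification, transannular closure), and the dienylic alcohol may ionize. Fallback: spend the halogen on the allene before the triene is present, and install the tether by substitution instead of cohalogenation. From 16, bromine at −78 °C would give the α-bromo ether 2,3-dibromo-3-methoxyprop-1-ene F8, used at once. Alcohol 15 and i-Pr2NEt would displace its α-bromide (haloether alkylation) and come back to the route at 17.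

**Further compounds**

F1 | step 8 | (1E,5Z,7Z,9S)-5-{[(4-methoxybenzyl)oxy]methyl}-10-oxabicyclo[7.2.1]dodeca-1,5,7-trien-11-one | O=C1O[C@@H]2/C=C\C=C(/COCc3ccc(OC)cc3)CC/C=C1\C2
F2 | step 8 | (1S,2Z,4Z,8E)-9-(hydroxymethyl)-5-{[(4-methoxybenzyl)oxy]methyl}cyclodeca-2,4,8-trien-1-ol | O[C@@H]1/C=C\C=C(/COCc2ccc(OC)cc2)CC/C=C(/CO)C1
F3 | step 10 | (1S,2Z,4Z,8E)-1-(2-bromo-1-ethoxyethoxy)-9-{[(tert-butyldimethylsilyl)oxy]methyl}-5-{[(4-methoxybenzyl)oxy]methyl}cyclodeca-2,4,8-triene | BrCC(OCC)O[C@@H]1/C=C\C=C(/COCc2ccc(OC)cc2)CC/C=C(/CO[Si](C)(C)C(C)(C)C)C1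
F4 | step 10 | (3aR,5Z,9E,11aS)-10-{[(tert-butyldimethylsilyl)oxy]methyl}-2-ethoxy-6-{[(4-methoxybenzyl)oxy]methyl}-2,3,3a,4,7,8,11,11a-octahydrocyclodeca[b]furan | C1C(OCC)O[C@H]2C/C(CO[Si](C)(C)C(C)(C)C)=C\CC/C(COCc3ccc(OC)cc3)=C/C[C@H]12
F5 | step 10 | (3aR,5Z,9E,11aS)-10-{[(tert-butyldimethylsilyl)oxy]methyl}-6-{[(4-methoxybenzyl)oxy]methyl}-2,3,3a,4,7,8,11,11a-octahydrocyclodeca[b]furan-2-ol | C1C(O)O[C@H]2C/C(CO[Si](C)(C)C(C)(C)C)=C\CC/C(COCc3ccc(OC)cc3)=C/C[C@H]12
F6 | step 10 | (3aR,5Z,9E,11aS)-10-{[(tert-butyldimethylsilyl)oxy]methyl}-6-{[(4-methoxybenzyl)oxy]methyl}-3a,4,7,8,11,11a-hexahydrocyclodeca[b]furan-2(3H)-one | C1C(=O)O[C@H]2C/C(CO[Si](C)(C)C(C)(C)C)=C\CC/C(COCc3ccc(OC)cc3)=C/C[C@H]12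
F7 | step 10 | sodium enolate of (3aR,5Z,9E,11aS)-10-{[(tert-butyldimethylsilyl)oxy]methyl}-3-(hydroxymethylidene)-6-{[(4-methoxybenzyl)oxy]methyl}-3a,4,7,8,11,11a-hexahydrocyclodeca[b]furan-2(3H)-one | [Na+].[O-]C=C1C(=O)O[C@H]2C/C(CO[Si](C)(C)C(C)(C)C)=C\CC/C(COCc3ccc(OC)cc3)=C/C[C@H]12
F8 | step 9 | 2,3-dibromo-3-methoxyprop-1-ene | COC(Br)C(Br)=C
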